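**Direct plan and its weak points**

A direct plan would keep the benzene ring from the start: resorcinol bis(methoxymethyl) ether A1 would be lithiated between its oxygens, turned into an aryl(diethyl)alane and used to trigger a Beckmann rearrangement–aryl transfer on cyclopentanone oxime mesylate A2, giving cyclic imine A3.
Iridium-catalysed hydrogenation and reductive N-methylation would give arylpiperidine A4; C–H borylation–oxidation and iodination would give iodophenol A5; a carbonylative alkyne annulation would close flavone A6; copper hydride reduction and acidic MOM removal would finish.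
Weakest steps:
(1) The rearrangement–arylation that makes the aryl–piperidine bond: aryl transfer from a di-ortho-alkoxy aryl(dialkyl)alane to a nitrilium ion is without precedent, competes with ethyl transfer, needs the arene in twofold excess, and the whole route rests on it.
(2) The run of borylation–oxidation, iodination and carbonylative annulation: three steps on an oxidisable benzylic amine that only place functional groups on ring A so that ring C can be closed afterwards.
(3) The conjugate reduction that sets C2 last: a 5-alkoxy-6-substituted flavone is a hindered acceptor, the remote piperidine centre raises a matched/mismatched question, and the warm acid that follows invites chalcone-type opening at C2 and ionisation at the benzylic amine centre.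

**Retrosynthetic overview of the new route**

Ring A (C4a, C5, C6, C7, C8, C8a) is built last by a Danheiser benzannulation between two partners. The vinylketene from a (2S)-6-(diazoacetyl)-2-phenyl-2,3-dihydropyran-4-one (ring C complete) supplies C5, C8, C8a and C4a. A (2R)-piperidin-2-yl siloxyalkyne supplies C6 and C7. Bonds C5–C6, C7–C8 and C4a–C5 form in one operation.
Ring order: piperidine (from D-pipecolate), then ring C (asymmetric aldol–cyclocondensation of benzaldehyde with a 2,4-dioxo ester diene), then ring A. The direct plan closes them in the order A, piperidine, C.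
The mechanism places the piperidinyl carbon between the ketene-derived C5–OH and the ynol-ether-derived C7–O, with O1 already para to it. There is therefore no C6/C8 question, no arene C–H oxidation or halogenation, and no unprecedented rearrangement.
Both stereocentres arrive in small fragments (chiral pool; ligand-controlled aldol) and are spectators afterwards. Nothing is reduced late; the end is a mild deprotection and N-methylation.

Key step: step 6

Remark on the chemistry: the SMILES is read as (2S) at C2 of the flavanone and (2R) at C2 of the piperidine. Flavanone numbering (O1, C2, C3, C4, C4a, C5–C8, C8a) is used for the product; pyranone numbering (O1, C2 bearing phenyl, C3, C4 carbonyl, C5, C6) is used for the ring C fragment.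

**Route**

Step 1
Reactants: 1 1-tert-butyl 2-methyl (2R)-piperidine-1,2-dicarboxylate (methyl N-Boc-D-pipecolate)
Product: 3 tert-butyl (2R)-2-({[tri(propan-2-yl)silyl]oxy}ethynyl)piperidine-1-carboxylate, via lithium ynolate 2 (not isolated)
Conditions: CH2Br2, LiTMP, THF, −78 °C; then 1; LiHMDS; n-BuLi, −78 → 0 °C; i-Pr3SiOTf, −78 °C → rt
Reagents that add atoms: dibromomethane, BrCBr; triisopropylsilyl trifluoromethanesulfonate, CC(C)[Si](C(C)C)(C(C)C)OS(=O)(=O)C(F)(F)F
Why: Kowalski ester homologation stopped at the ynolate stage: LiCHBr2 adds to the ester, the derived dibromo enolate undergoes bromine–lithium exchange and a carbenoid 1,2-shift of the piperidinyl carbon with retention (the stereocentre is never α to a free ketone and so is not enolised), and the bulky silyl triflate traps the ynolate on oxygen.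

Step 2
Reactants: 4 methyl 2,4-dioxopentanoate
Product: 5 methyl 2,4-bis[(trimethylsilyl)oxy]penta-2,4-dienoate (geometry at C2=C3 not decisive)
Conditions: Me3SiOTf (2.2 equiv), Et3N (2.5 equiv), Et2O, 0 °C → rt; pentane extraction, used crude
Reagents that add atoms: trimethylsilyl trifluoromethanesulfonate, C[Si](C)(C)OS(=O)(=O)C(F)(F)F
Why: Silyl enol ether formation by soft enolisation, the standard entry to 1,3-bis(silyloxy)dienes from 1,3-dicarbonyl compounds; only this cross-conjugated diene can form, because C3 and C5 are the only enolisable carbons.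

Step 3
Reactants: 5 methyl 2,4-bis[(trimethylsilyl)oxy]penta-2,4-dienoate; 6 benzaldehyde
Product: 8 methyl (2S)-4-oxo-2-phenyl-3,4-dihydro-2H-pyran-6-carboxylate, via silyl aldol adduct 7 (not isolated)
Conditions: Ti(Oi-Pr)4 (10 mol %), (S)-BINOL (20 mol %), 4 Å MS, THF, −20 °C; then CF3CO2H, CH2Cl2, 0 °C → rt
Reagents that add atoms: none
Why: Vinylogous Mukaiyama aldol addition of the terminal enol silane carbon of 5 to benzaldehyde on the chiral BINOL–titanium Lewis acid (the aldol pathway of asymmetric hetero-Diels–Alder reactions of siloxydienes) should set the carbinol centre (S) by ligand-controlled Si-face attack, and the acid then removes the silyl groups and condenses the δ-hydroxyl with the enolised 2-oxo ester to the vinylogous ester of ring C without breaking the C–O bond at the stereocentre; the sense of induction would be checked on 8 and (R)-BINOL used if it were opposite.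

Step 4
Reactants: 8 methyl (2S)-4-oxo-2-phenyl-3,4-dihydro-2H-pyran-6-carboxylate
Product: 9 (2S)-4-oxo-2-phenyl-3,4-dihydro-2H-pyran-6-carboxylic acid
Conditions: Me3SnOH (3 equiv), ClCH2CH2Cl, 70 °C; 0.5 M aq. HCl wash
Reagents that add atoms: trimethyltin hydroxide, C[Sn](C)(C)O
Why: Ester hydrolysis with trimethyltin hydroxide, a near-neutral hydroxide-transfer reagent, chosen because free hydroxide could enolise C3 and expel the ring oxygen (β-elimination with loss of the C2 configuration) or add to C6.

Step 5
Reactants: 9 (2S)-4-oxo-2-phenyl-3,4-dihydro-2H-pyran-6-carboxylic acid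
Product: 11 (2S)-6-(diazoacetyl)-2-phenyl-2,3-dihydro-4H-pyran-4-one, via acid chloride 10 (not isolated)
Conditions: (COCl)2, DMF (cat.), CH2Cl2, 0 °C → rt, evaporate; Me3SiCHN2 (2 equiv), THF/MeCN, 0 °C
Reagents that add atoms: (trimethylsilyl)diazomethane, C[Si](C)(C)C=[N+]=[N-]
Why: Acylation of a diazoalkane by an acid chloride (the first half of an Arndt–Eistert sequence), run with the silylated, less dipolarophile-prone reagent at 0 °C so that C-acylation and loss of the silyl group as its chloride outrun cycloaddition to the donor-substituted enone double bond.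

Step 6
Reactants: 11 (2S)-6-(diazoacetyl)-2-phenyl-2,3-dihydro-4H-pyran-4-one; 3 tert-butyl (2R)-2-({[tri(propan-2-yl)silyl]oxy}ethynyl)piperidine-1-carboxylate
Product: 15 tert-butyl (2R)-2-[(2S)-5-hydroxy-4-oxo-2-phenyl-7-{[tri(propan-2-yl)silyl]oxy}-3,4-dihydro-2H-chromen-6-yl]piperidine-1-carboxylate, via vinylketene 12 (not isolated), via vinylcyclobutenone 13 (not isolated), via dienylketene 14 (not isolated)
Conditions: 11 (1.0 equiv), 3 (1.5 equiv), degassed ClCH2CH2Cl (0.05 M), hν (440 nm LED), 20 °C until N2 evolution stops; then dark, 80 °C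
Reagents that add atoms: none
Why: Danheiser benzannulation in its photochemical Wolff variant: irradiation of 11 expels N2 with migration of the pyranonyl group to give vinylketene 12, which the electron-rich siloxyalkyne 3 captures in a regioselective [2+2] cycloaddition (ketene carbonyl carbon to the alkyne carbon remote from oxygen) to give cyclobutenone 13; 4π-electrocyclic opening gives dienylketene 14, and 6π-electrocyclisation onto the enone α-carbon of ring C (the future C4a) followed by tautomerisation gives the phenol. The closest known reaction type is the benzannulation of α,β-unsaturated and aryl α-diazo ketones with siloxyalkynes to 3-siloxyphenols. Ring A is closed in a 6π-electrocyclic mode (bond C4a–C5) after bonds C5–C6 and C7–C8 have been made in the [2+2] step, while ring C and the piperidine are carried in intact. No stereocentre is created: C2 of ring C and C2 of the piperidine are spectators under neutral, non-enolising conditions and keep the configuration set in steps 3 and 1. The regiochemistry is fixed by the substrates: the polarisation of the ynol ether places the piperidinyl carbon between the ketene-derived C5 hydroxyl and the C7 silyl ether, O1 is already bonded to C8a para to that carbon, and the C4 carbonyl is trans to the ketene arm across the ring double bond, so closure can only take place at the C–H carbon (no α-pyrone). The long wavelength should excite only the diazo chromophore, and the new C5 hydroxyl, hydrogen-bonded to C4=O and flanked by the piperidine, should be slow to be acylated by unreacted ketene.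

Step 7
Reactants: 15 tert-butyl (2R)-2-[(2S)-5-hydroxy-4-oxo-2-phenyl-7-{[tri(propan-2-yl)silyl]oxy}-3,4-dihydro-2H-chromen-6-yl]piperidine-1-carboxylate
Product: 18 (2S)-5,7-dihydroxy-6-[(2R)-1-methylpiperidin-2-yl]-2-phenyl-2,3-dihydro-4H-chromen-4-one, via amine hydrochloride 16 (not isolated), via N-methyl silyl ether 17 (not isolated)
Conditions: 4 M HCl in 1,4-dioxane, 0 °C → rt, evaporate; 37 % aq. HCHO, NaBH(OAc)3, NaOAc, ClCH2CH2Cl, 0 °C → rt; aq. NaHCO3 (pH 7–8), extract; crude in MeOH, KHF2, rt
Reagents that add atoms: formaldehyde, C=O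
Why: Acidolysis of the tert-butyl carbamate, reductive amination of the secondary amine with formaldehyde and NaBH(OAc)3 (which leaves the hydrogen-bonded aryl ketone alone) while O7 is still silylated, and bifluoride cleavage of the aryl silyl ether para to the carbonyl are all run at or below room temperature without base, so neither chalcone-type opening at C2 nor ionisation at the benzylic amine centre is invited.

**Compound list**

1 | 1-tert-butyl 2-methyl (2R)-piperidine-1,2-dicarboxylate | CC(C)(C)OC(=O)N1CCCC[C@@H]1C(=O)OC | starting material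
2 | lithium 2-[(2R)-1-(tert-butoxycarbonyl)piperidin-2-yl]ethynolate | CC(C)(C)OC(=O)N1CCCC[C@@H]1C#C[O-].[Li+] | intermediate
3 | tert-butyl (2R)-2-({[tri(propan-2-yl)silyl]oxy}ethynyl)piperidine-1-carboxylate | CC(C)(C)OC(=O)N1CCCC[C@@H]1C#CO[Si](C(C)C)(C(C)C)C(C)C | intermediate
4 | methyl 2,4-dioxopentanoate | COC(=O)C(=O)CC(C)=O | starting material
5 | methyl 2,4-bis[(trimethylsilyl)oxy]penta-2,4-dienoate | COC(=O)C(O[Si](C)(C)C)=CC(=C)O[Si](C)(C)C | intermediate
6 | benzaldehyde | O=Cc1ccccc1 | starting material
7 | methyl (6S)-4-oxo-6-phenyl-2,6-bis[(trimethylsilyl)oxy]hex-2-enoate | COC(=O)C(O[Si](C)(C)C)=CC(=O)C[C@@H](c1ccccc1)O[Si](C)(C)C | intermediate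
8 | methyl (2S)-4-oxo-2-phenyl-3,4-dihydro-2H-pyran-6-carboxylate | COC(=O)C1=CC(=O)C[C@@H](c2ccccc2)O1 | intermediate
9 | (2S)-4-oxo-2-phenyl-3,4-dihydro-2H-pyran-6-carboxylic acid | OC(=O)C1=CC(=O)C[C@@H](c2ccccc2)O1 | intermediate
10 | (2S)-4-oxo-2-phenyl-3,4-dihydro-2H-pyran-6-carbonyl chloride | ClC(=O)C1=CC(=O)C[C@@H](c2ccccc2)O1 | intermediate
11 | (2S)-6-(diazoacetyl)-2-phenyl-2,3-dihydro-4H-pyran-4-one | [N-]=[N+]=CC(=O)C1=CC(=O)C[C@@H](c2ccccc2)O1 | intermediate
12 | (2S)-6-(2-oxoethenyl)-2-phenyl-2,3-dihydro-4H-pyran-4-one | O=C=CC1=CC(=O)C[C@@H](c2ccccc2)O1 | intermediate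
13 | tert-butyl (2R)-2-{4-oxo-3-[(2S)-4-oxo-2-phenyl-3,4-dihydro-2H-pyran-6-yl]-2-{[tri(propan-2-yl)silyl]oxy}cyclobut-1-en-1-yl}piperidine-1-carboxylate (mixture at the ring CH) | CC(C)(C)OC(=O)N1CCCC[C@@H]1C1=C(O[Si](C(C)C)(C(C)C)C(C)C)C(C2=CC(=O)C[C@@H](c3ccccc3)O2)C1=O | intermediate
14 | tert-butyl (2R)-2-{1-oxo-4-[(2S)-4-oxo-2-phenyl-3,4-dihydro-2H-pyran-6-yl]-3-{[tri(propan-2-yl)silyl]oxy}buta-1,3-dien-2-yl}piperidine-1-carboxylate | CC(C)(C)OC(=O)N1CCCC[C@@H]1C(=C=O)C(O[Si](C(C)C)(C(C)C)C(C)C)=CC1=CC(=O)C[C@@H](c2ccccc2)O1 | intermediate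
15 | tert-butyl (2R)-2-[(2S)-5-hydroxy-4-oxo-2-phenyl-7-{[tri(propan-2-yl)silyl]oxy}-3,4-dihydro-2H-chromen-6-yl]piperidine-1-carboxylate | CC(C)(C)OC(=O)N1CCCC[C@@H]1c1c(O[Si](C(C)C)(C(C)C)C(C)C)cc2c(c1O)C(=O)C[C@@H](c1ccccc1)O2 | intermediate
16 | (2S)-5-hydroxy-2-phenyl-6-[(2R)-piperidin-2-yl]-7-{[tri(propan-2-yl)silyl]oxy}-2,3-dihydro-4H-chromen-4-one hydrochloride | Cl.N1CCCC[C@@H]1c1c(O[Si](C(C)C)(C(C)C)C(C)C)cc2c(c1O)C(=O)C[C@@H](c1ccccc1)O2 | intermediate
17 | (2S)-5-hydroxy-6-[(2R)-1-methylpiperidin-2-yl]-2-phenyl-7-{[tri(propan-2-yl)silyl]oxy}-2,3-dihydro-4H-chromen-4-one | CN1CCCC[C@@H]1c1c(O[Si](C(C)C)(C(C)C)C(C)C)cc2c(c1O)C(=O)C[C@@H](c1ccccc1)O2 | intermediate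
18 | (2S)-5,7-dihydroxy-6-[(2R)-1-methylpiperidin-2-yl]-2-phenyl-2,3-dihydro-4H-chromen-4-one | CN1CCCC[C@@H]1c1c(O)cc2c(c1O)C(=O)C[C@@H](c1ccccc1)O2 | target

**Step count and risks**

Total step count: 7. Longest linear sequence: 6 (steps 2, 3, 4, 5, 6, 7); step 1 is the convergent branch.

Steps most likely to fail:

Step 6 (key step). The risks are excitation of the enone of ring C or of the product instead of the diazo group, slow capture of the ketene by the branched, carbamate-flanked alkyne (leading to ketene dimerisation or acylation of the product phenol), and participation of the carbamate carbonyl during the cycloaddition. The fallback reaches the same ketene without light. It sets out from 11: Arndt–Eistert homologation (AgOBz cat., Et3N, THF/H2O, dark) should give [(2S)-4-oxo-2-phenyl-3,4-dihydro-2H-pyran-6-yl]acetic acid F1, and (COCl)2 with catalytic DMF should give [(2S)-4-oxo-2-phenyl-3,4-dihydro-2H-pyran-6-yl]acetyl chloride F2. Slow addition of F2 to 3 and i-Pr2NEt in toluene (0 → 80 °C) would generate vinylketene 12 by dehydrochlorination at low stationary concentration. The cascade then continues through 13 and 14, and the route is rejoined at 15.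

Step 3. The risks are poor facial selectivity, or attack at the wrong carbon of the ester-substituted diene, and incomplete cyclodehydration. The fallback sets out from 6. An aldol addition of acetone catalysed by a D-proline-derived prolinamide should give (4S)-4-hydroxy-4-phenylbutan-2-one F3. Silylation (t-BuMe2SiCl, imidazole, DMF) gives (4S)-4-{[tert-butyl(dimethyl)silyl]oxy}-4-phenylbutan-2-one F4. Kinetic enolisation at the methyl group and Claisen condensation with dimethyl oxalate (LiHMDS, THF, −78 °C) gives methyl (6S)-6-{[tert-butyl(dimethyl)silyl]oxy}-2,4-dioxo-6-phenylhexanoate F5. Treatment with CF3CO2H in CH2Cl2 removes the silyl group and closes ring C, and the route is rejoined at 8.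

Step 1. The risks are attack of the alkyllithium on the carbamate or lithiation next to nitrogen while the carbenoid is warmed, partial enolisation of 1 before addition (erosion of enantiopurity), and C- instead of O-silylation. The fallback sets out from 1. Reduction with i-Bu2AlH (toluene, −78 °C) gives tert-butyl (2R)-2-formylpiperidine-1-carboxylate F6. Ohira–Bestmann alkynylation (dimethyl (1-diazo-2-oxopropyl)phosphonate, K2CO3, MeOH, 0 °C) gives tert-butyl (2R)-2-ethynylpiperidine-1-carboxylate F7. Deprotonation with LiHMDS and oxidation of the acetylide with t-BuOOLi (THF, −78 → 0 °C) gives ynolate 2 with no alkyllithium present, and i-Pr3SiOTf returns the route to 3.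

**Further compounds**

F1 | step 6 | [(2S)-4-oxo-2-phenyl-3,4-dihydro-2H-pyran-6-yl]acetic acid | OC(=O)CC1=CC(=O)C[C@@H](c2ccccc2)O1
F2 | step 6 | [(2S)-4-oxo-2-phenyl-3,4-dihydro-2H-pyran-6-yl]acetyl chloride | ClC(=O)CC1=CC(=O)C[C@@H](c2ccccc2)O1
F3 | step 3 | (4S)-4-hydroxy-4-phenylbutan-2-one | CC(=O)C[C@@H](c1ccccc1)O
F4 | step 3 | (4S)-4-{[tert-butyl(dimethyl)silyl]oxy}-4-phenylbutan-2-one | CC(=O)C[C@@H](c1ccccc1)O[Si](C)(C)C(C)(C)C
F5 | step 3 | methyl (6S)-6-{[tert-butyl(dimethyl)silyl]oxy}-2,4-dioxo-6-phenylhexanoate | COC(=O)C(=O)CC(=O)C[C@@H](c1ccccc1)O[Si](C)(C)C(C)(C)C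
F6 | step 1 | tert-butyl (2R)-2-formylpiperidine-1-carboxylate | CC(C)(C)OC(=O)N1CCCC[C@@H]1C=O
F7 | step 1 | tert-butyl (2R)-2-ethynylpiperidine-1-carboxylate | CC(C)(C)OC(=O)N1CCCC[C@@H]1C#C
A1 | direct plan | 1,3-bis(methoxymethoxy)benzene | COCOc1cccc(OCOC)c1
A2 | direct plan | cyclopentanone O-(methylsulfonyl)oxime | CS(=O)(=O)ON=C1CCCC1
A3 | direct plan | 6-[2,6-bis(methoxymethoxy)phenyl]-2,3,4,5-tetrahydropyridine | COCOc1cccc(OCOC)c1C1=NCCCC1
A4 | direct plan | (2R)-2-[2,6-bis(methoxymethoxy)phenyl]-1-methylpiperidine | CN1CCCC[C@@H]1c1c(OCOC)cccc1OCOC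
A5 | direct plan | 2-iodo-3,5-bis(methoxymethoxy)-4-[(2R)-1-methylpiperidin-2-yl]phenol | CN1CCCC[C@@H]1c1c(OCOC)cc(O)c(I)c1OCOC
A6 | direct plan | 5,7-bis(methoxymethoxy)-6-[(2R)-1-methylpiperidin-2-yl]-2-phenyl-4H-chromen-4-one | CN1CCCC[C@@H]1c1c(OCOC)cc2oc(-c3ccccc3)cc(=O)c2c1OCOC
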